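**Plan**
1. Retrosynthetic cuts, in order: the O-8 MOM group; the ring A C-5–CMe2 bond (retro-aromatic Claisen, back to an O-4 prenyl ether); the ring A C-1–CH2 bond of the propane bridge; then in ring B the C-5–prenyl bond, C-5–Br, and the chroman O-1–C-2 and C-4–C-4a bonds. The starting materials are methyl dihydroferulate and resorcinol.
2. Enabling feature: ring A C-1 lies ortho to the C-2 OH and para to the C-4 oxygen, so it is the enol-like carbon of a resorcinol. The C-2 OH can hold a boron atom that also binds the aldehyde oxygen of a ring B propanal. The aryl–CH2 bond then forms from an unfunctionalised C–H inside a temporary 1,3,2-benzodioxaborinine ring.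
3. The extra benzylic oxygen is ortho-hydroxybenzylic. It leaves again through an o-quinone methide, which borohydride reduces without touching any alkene.
4. Forward order: chroman ring of B, C-5 prenyl group, propanal, union with ring A, deoxygenation, [3,3] shift, deprotection. The O-4 prenyl ether acts as para donor and blocking group during the union and then becomes the 1,1-dimethylallyl group.
5. Stereochemistry: none has to be set. The stereocentres that appear on the way are racemic and are erased.

Key step: step 8

Remark on the chemistry: kazinol D has no stereocentre and no E/Z-stereogenic alkene, so the requirement for a single enantiomer is met by the achiral compound itself.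

**Step 1**
Reactants: 1 methyl 3-(4-hydroxy-3-methoxyphenyl)propanoate (methyl dihydroferulate)
Product: 3 methyl 3-(8-methoxy-2,2-dimethylchroman-6-yl)propanoate, via methyl 3-[4-hydroxy-3-methoxy-5-(3-methylbut-2-en-1-yl)phenyl]propanoate 2 (not isolated)
Conditions: isoprene (1.5 equiv), AgOTf (5 mol %), ClCH2CH2Cl, rt
Reagents that add atoms: isoprene, C=CC(C)=C
Why: In this chroman annulation of a phenol with isoprene (Friedel–Crafts prenylation, then hydroalkoxylation), the prenyl cation equivalent enters ortho to the free OH, the only open ortho/para site of that donor, and the phenol then adds in the Markovnikov sense to the alkene of 2 to close the six-membered ether.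

**Step 2**
Reactants: 3 methyl 3-(8-methoxy-2,2-dimethylchroman-6-yl)propanoate
Product: 4 methyl 3-(8-hydroxy-2,2-dimethylchroman-6-yl)propanoate
Conditions: BBr3 (1.5 equiv), CH2Cl2, −78 to 0 °C; then H2O
Reagents that add atoms: none
Why: In this Lewis-acid aryl methyl ether cleavage, bromide attacks the unhindered O-methyl carbon of the boron-bound ether faster than the tertiary ring C–O bond or the ester reacts at this temperature.

**Step 3**
Reactants: 4 methyl 3-(8-hydroxy-2,2-dimethylchroman-6-yl)propanoate
Product: 5 methyl 3-(5-bromo-8-hydroxy-2,2-dimethylchroman-6-yl)propanoate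
Conditions: NBS (1.0 equiv), MeCN, −20 to 0 °C, dark
Reagents that add atoms: N-bromosuccinimide, O=C1CCC(=O)N1Br
Why: In this electrophilic aromatic bromination the free C-8 OH directs to its para carbon C-5, because the ortho/para sites of the ring oxygen are all substituted and the polar solvent favours para over the ortho carbon C-7.

**Step 4**
Reactants: 5 methyl 3-(5-bromo-8-hydroxy-2,2-dimethylchroman-6-yl)propanoate
Product: 6 methyl 3-[5-bromo-8-(methoxymethoxy)-2,2-dimethylchroman-6-yl]propanoate
Conditions: MOMCl, i-Pr2NEt, CH2Cl2, 0 °C to rt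
Reagents that add atoms: chloromethyl methyl ether, COCCl
Why: This is a standard O-alkylation of a phenol to its MOM acetal, a group that should survive Pd/fluoride, DIBAL-H, weak acid at reflux, hot alkaline borohydride and 195 °C.

**Step 5**
Reactants: 6 methyl 3-[5-bromo-8-(methoxymethoxy)-2,2-dimethylchroman-6-yl]propanoate
Product: 7 methyl 3-[8-(methoxymethoxy)-2,2-dimethyl-5-(3-methylbut-2-en-1-yl)chroman-6-yl]propanoate
Conditions: tributyl(prenyl)stannane, Pd(P-t-Bu3)2 (5 mol %), CsF, dioxane, 100 °C
Reagents that add atoms: tributyl(3-methylbut-2-en-1-yl)stannane, CCCC[Sn](CCCC)(CCCC)CC=C(C)C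
Why: In this Stille coupling the bulky, electron-rich Pd(0) inserts into the doubly ortho-substituted C–Br bond, and the allyl-palladium species should eliminate at its CH2 end, because the flanked aryl group cannot bond to the tertiary end, which gives the linear prenyl group.

**Step 6**
Reactants: 7 methyl 3-[8-(methoxymethoxy)-2,2-dimethyl-5-(3-methylbut-2-en-1-yl)chroman-6-yl]propanoate
Product: 8 3-[8-(methoxymethoxy)-2,2-dimethyl-5-(3-methylbut-2-en-1-yl)chroman-6-yl]propanal
Conditions: DIBAL-H (1.05 equiv), CH2Cl2, −78 °C; Rochelle salt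
Reagents that add atoms: none
Why: This low-temperature partial reduction of a methyl ester stops at the aldehyde oxidation level until work-up, and the alkene, MOM group and chroman are inert to it.

**Step 7**
Reactants: 9 resorcinol (used in excess)
Product: 10 3-[(3-methylbut-2-en-1-yl)oxy]phenol
Conditions: prenyl bromide, K2CO3, acetone, reflux
Reagents that add atoms: 1-bromo-3-methylbut-2-ene, CC(C)=CCBr
Why: This is a Williamson mono-etherification in which the excess of the cheap diol limits double alkylation, and carbonate in acetone favours O- over C-prenylation.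

**Step 8**
Reactants: 8 3-[8-(methoxymethoxy)-2,2-dimethyl-5-(3-methylbut-2-en-1-yl)chroman-6-yl]propanal; 10 3-[(3-methylbut-2-en-1-yl)oxy]phenol (1.5 equiv)
Product: 12 rac-2-phenyl-7-(prenyloxy)-4-{2-[8-(methoxymethoxy)-2,2-dimethyl-5-prenylchroman-6-yl]ethyl}-4H-1,3,2-benzodioxaborinine, via 3-[(3-methylbut-2-en-1-yl)oxy]phenyl hydrogen phenylboronate 11 (not isolated)
Conditions: PhB(OH)2 (1.5 equiv), EtCO2H (0.3 equiv), PhH, reflux, Dean–Stark
Reagents that add atoms: phenylboronic acid, OB(O)c1ccccc1
Why: Phenol 10 and PhB(OH)2 condense to boronate 11, whose boron binds the aldehyde oxygen of 8, so that the ortho carbon of ring A attacks the activated C=O through a six-membered, [3,3]-like cyclic transition state, and tautomerisation then restores the arene. The closest known reaction type is the phenylboronic-acid-templated, ortho-specific hydroxyalkylation of phenols with aliphatic aldehydes, which is also used on 3-alkoxyphenols. The only ring closed is the temporary 1,3,2-dioxaborinine, formed in a 6-endo-trig sense on the boron-bound carbonyl while the trap removes the two waters. The new benzylic stereocentre C-4 is under no control, forms as a racemate and is erased in step 9. The step needs C- over O-attack, ortho over para, and C-6 over C-2 of 10: the boron tether reaches only ortho carbons, and C-6 is para to the prenyloxy donor and open, whereas C-2 is flanked by two oxygens. The MOM group on O-8 keeps ring B from using its own OH/C-7 pair for an intramolecular version that would give an indanol, and the weak acid should leave both trisubstituted alkenes and the aryl prenyl ether alone.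

**Step 9**
Reactants: 12 rac-2-phenyl-7-(prenyloxy)-4-{2-[8-(methoxymethoxy)-2,2-dimethyl-5-prenylchroman-6-yl]ethyl}-4H-1,3,2-benzodioxaborinine
Product: 15 2-{3-[8-(methoxymethoxy)-2,2-dimethyl-5-prenylchroman-6-yl]propyl}-5-(prenyloxy)phenol, via rac-1-[2-hydroxy-4-(prenyloxy)phenyl]-3-[8-(methoxymethoxy)-2,2-dimethyl-5-prenylchroman-6-yl]propan-1-ol 13 (not isolated), via 6-{3-[8-(methoxymethoxy)-2,2-dimethyl-5-prenylchroman-6-yl]propylidene}-3-(prenyloxy)cyclohexa-2,4-dien-1-one 14 (not isolated)
Conditions: NaBH4 (10 equiv), 2 M aq NaOH–EtOH–THF, reflux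
Reagents that add atoms: none
Why: In this alkaline borohydride deoxygenation of an o-hydroxybenzyl alcohol, hydroxide takes the boron off to give 13, the ortho phenoxide (helped by the para prenyloxy donor) expels the benzylic oxygen to give o-quinone methide 14, and hydride adds 1,4 to its exocyclic carbon, while the base-stable MOM group keeps ring B a neutral ether so that C-7 does not close an indane onto 14.

**Step 10**
Reactants: 15 2-{3-[8-(methoxymethoxy)-2,2-dimethyl-5-prenylchroman-6-yl]propyl}-5-(prenyloxy)phenol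
Product: 17 4-{3-[8-(methoxymethoxy)-2,2-dimethyl-5-prenylchroman-6-yl]propyl}-6-(2-methylbut-3-en-2-yl)benzene-1,3-diol (8-O-MOM kazinol D), via rac-3-hydroxy-4-{3-[8-(methoxymethoxy)-2,2-dimethyl-5-prenylchroman-6-yl]propyl}-6-(2-methylbut-3-en-2-yl)cyclohexa-2,4-dien-1-one 16 (not isolated)
Conditions: PhNEt2, 195 °C, sealed tube, Ar, short reaction time
Reagents that add atoms: none
Why: In this aromatic Claisen rearrangement the [3,3] shift delivers the O-4 prenyl group with allyl inversion as a 1,1-dimethylallyl group to C-5, the ortho carbon not flanked by two oxygens, after which dienone 16 enolises, the chain at the para carbon blocks a productive Cope shift, and the basic solvent suppresses ring closure of the new phenol onto the vinyl group.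

**Step 11**
Reactants: 17 8-O-MOM kazinol D
Product: 18 kazinol D
Conditions: conc. HCl (cat.), MeOH, rt to 40 °C
Reagents that add atoms: none
Why: In this acid-catalysed acetal exchange methanol carries the formaldehyde unit away, and the dilute acid at low temperature should not protonate the monosubstituted vinyl group next to the phenol or the C-5 prenyl group, which has no ortho OH.

**Compound list**
1 | methyl 3-(4-hydroxy-3-methoxyphenyl)propanoate | COC(=O)CCc1ccc(O)c(OC)c1 | starting material
2 | methyl 3-[4-hydroxy-3-methoxy-5-(3-methylbut-2-en-1-yl)phenyl]propanoate | COC(=O)CCc1cc(CC=C(C)C)c(O)c(OC)c1 | intermediate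
3 | methyl 3-(8-methoxy-2,2-dimethylchroman-6-yl)propanoate | COC(=O)CCc1cc(OC)c2OC(C)(C)CCc2c1 | intermediate
4 | methyl 3-(8-hydroxy-2,2-dimethylchroman-6-yl)propanoate | COC(=O)CCc1cc(O)c2OC(C)(C)CCc2c1 | intermediate
5 | methyl 3-(5-bromo-8-hydroxy-2,2-dimethylchroman-6-yl)propanoate | COC(=O)CCc1cc(O)c2OC(C)(C)CCc2c1Br | intermediate
6 | methyl 3-[5-bromo-8-(methoxymethoxy)-2,2-dimethylchroman-6-yl]propanoate | COCOc1cc(CCC(=O)OC)c(Br)c2CCC(C)(C)Oc12 | intermediate
7 | methyl 3-[8-(methoxymethoxy)-2,2-dimethyl-5-(3-methylbut-2-en-1-yl)chroman-6-yl]propanoate | COCOc1cc(CCC(=O)OC)c(CC=C(C)C)c2CCC(C)(C)Oc12 | intermediate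
8 | 3-[8-(methoxymethoxy)-2,2-dimethyl-5-(3-methylbut-2-en-1-yl)chroman-6-yl]propanal | COCOc1cc(CCC=O)c(CC=C(C)C)c2CCC(C)(C)Oc12 | intermediate
9 | resorcinol | Oc1cccc(O)c1 | starting material
10 | 3-[(3-methylbut-2-en-1-yl)oxy]phenol | CC(C)=CCOc1cccc(O)c1 | intermediate
11 | 3-[(3-methylbut-2-en-1-yl)oxy]phenyl hydrogen phenylboronate | CC(C)=CCOc1cccc(OB(O)c2ccccc2)c1 | intermediate
12 | rac-2-phenyl-7-(prenyloxy)-4-{2-[8-(methoxymethoxy)-2,2-dimethyl-5-prenylchroman-6-yl]ethyl}-4H-1,3,2-benzodioxaborinine | CC(C)=CCOc1ccc2C(CCc3cc(OCOC)c4OC(C)(C)CCc4c3CC=C(C)C)OB(c3ccccc3)Oc2c1 | intermediate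
13 | rac-1-[2-hydroxy-4-(prenyloxy)phenyl]-3-[8-(methoxymethoxy)-2,2-dimethyl-5-prenylchroman-6-yl]propan-1-ol | CC(C)=CCOc1ccc(C(O)CCc2cc(OCOC)c3OC(C)(C)CCc3c2CC=C(C)C)c(O)c1 | intermediate
14 | 6-{3-[8-(methoxymethoxy)-2,2-dimethyl-5-prenylchroman-6-yl]propylidene}-3-(prenyloxy)cyclohexa-2,4-dien-1-one | CC(C)=CCOC1=CC(=O)C(=CCCc2cc(OCOC)c3OC(C)(C)CCc3c2CC=C(C)C)C=C1 | intermediate
15 | 2-{3-[8-(methoxymethoxy)-2,2-dimethyl-5-prenylchroman-6-yl]propyl}-5-(prenyloxy)phenol | CC(C)=CCOc1ccc(CCCc2cc(OCOC)c3OC(C)(C)CCc3c2CC=C(C)C)c(O)c1 | intermediate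
16 | rac-3-hydroxy-4-{3-[8-(methoxymethoxy)-2,2-dimethyl-5-prenylchroman-6-yl]propyl}-6-(2-methylbut-3-en-2-yl)cyclohexa-2,4-dien-1-one | C=CC(C)(C)C1C=C(CCCc2cc(OCOC)c3OC(C)(C)CCc3c2CC=C(C)C)C(O)=CC1=O | intermediate
17 | 4-{3-[8-(methoxymethoxy)-2,2-dimethyl-5-prenylchroman-6-yl]propyl}-6-(2-methylbut-3-en-2-yl)benzene-1,3-diol | C=CC(C)(C)c1cc(CCCc2cc(OCOC)c3OC(C)(C)CCc3c2CC=C(C)C)c(O)cc1O | intermediate
18 | kazinol D (achiral) | C=CC(C)(C)c1cc(CCCc2cc(O)c3c(c2CC=C(C)C)CCC(C)(C)O3)c(O)cc1O | target

**Step count**
Total steps: 11. Longest linear sequence: 10 (steps 1–6, then 8–11).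

**Steps most likely to fail**

Step 8. Three processes may interfere:
- attack through C-2 instead of C-6 of the phenol;
- self-aldol condensation of the enolisable aldehyde;
- thermal opening of the electron-rich dioxaborinine to the quinone methide, followed by a hydrogen shift to a styrene.

The fallback sets out from 8 and comes back at 15. It forms the same aryl–CH2 bond at the CH2 level by cross-coupling. Compound 8 is reduced with NaBH4 to 3-[8-(methoxymethoxy)-2,2-dimethyl-5-prenylchroman-6-yl]propan-1-ol F1. Treatment with I2/PPh3/imidazole turns this into the primary iodide F2, and zinc dust/LiCl in THF turns F2 into the alkylzinc iodide F3. In parallel, commercial 4-bromoresorcinol F4 is O-prenylated at the less hindered OH para to bromine (prenyl bromide, K2CO3) to 2-bromo-5-(prenyloxy)phenol F5. This is silylated (TBSCl, imidazole) to its tert-butyldimethylsilyl ether F6. Negishi coupling of F3 with F6 (Pd(OAc)2/SPhos, THF) gives the silyl-protected diarylpropane F7, and TBAF sets free 15.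

Step 9. Expulsion of the benzylic oxygen may be slow. Long heating would then allow tautomerisation of the quinone methide to a styrene, or reversal of the hydroxyalkylation.

The fallback sets out from 12 and comes back at 15. The boron is taken off 12 under neutral conditions by exchange with propane-1,3-diol, and diol 13 is isolated. Its phenol alone is acylated with ethyl chloroformate/Et3N at 0 °C to the aryl ethyl carbonate F8. NaBH4 in THF–water at 0 °C to rt then triggers migration of the carbonate to the benzylic oxygen. Ethyl carbonate is lost to give 14 far below reflux, and hydride capture gives 15.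

Step 10. Site selectivity between C-5 and C-3 may be poor. At the temperature needed, follow-up reactions of the product are also possible, namely abnormal Claisen isomerisation of the side chain and ring closure of the phenol onto the vinyl group.

The fallback sets out from 10 and comes back at 18. The rearrangement is moved to the small fragment, and a ring A piece that already carries the 1,1-dimethylallyl group is coupled.
- Compound 10 is acetylated to 3-(prenyloxy)phenyl acetate F9.
- F9 is rearranged thermally, and the isomers are separated at this cheap stage to give 3-hydroxy-4-(2-methylbut-3-en-2-yl)phenyl acetate F10.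
- MOMCl/i-Pr2NEt gives the MOM ether acetate F11.
- K2CO3/MeOH gives 3-(methoxymethoxy)-4-(2-methylbut-3-en-2-yl)phenol F12.
- Union of F12 with 8 under the conditions of step 8 gives the benzodioxaborinine F13.
- The conditions of step 9 give the bis-MOM ether of kazinol D F14.
- The conditions of step 11 remove both MOM groups to give 18.

**Further compounds**
F1 | step 8 | 3-[8-(methoxymethoxy)-2,2-dimethyl-5-prenylchroman-6-yl]propan-1-ol | COCOc1cc(CCCO)c(CC=C(C)C)c2CCC(C)(C)Oc12
F2 | step 8 | 6-(3-iodopropyl)-8-(methoxymethoxy)-2,2-dimethyl-5-prenylchroman | COCOc1cc(CCCI)c(CC=C(C)C)c2CCC(C)(C)Oc12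
F3 | step 8 | {3-[8-(methoxymethoxy)-2,2-dimethyl-5-prenylchroman-6-yl]propyl}zinc iodide | COCOc1cc(CCC[Zn]I)c(CC=C(C)C)c2CCC(C)(C)Oc12
F4 | step 8 | 4-bromoresorcinol (bought) | Oc1ccc(Br)c(O)c1
F5 | step 8 | 2-bromo-5-(prenyloxy)phenol | CC(C)=CCOc1ccc(Br)c(O)c1
F6 | step 8 | [2-bromo-5-(prenyloxy)phenoxy](tert-butyl)dimethylsilane | CC(C)=CCOc1ccc(Br)c(O[Si](C)(C)C(C)(C)C)c1
F7 | step 8 | tert-butyldimethylsilyl ether of 15 | CC(C)=CCOc1ccc(CCCc2cc(OCOC)c3OC(C)(C)CCc3c2CC=C(C)C)c(O[Si](C)(C)C(C)(C)C)c1
F8 | step 9 | rac-ethyl 2-{1-hydroxy-3-[8-(methoxymethoxy)-2,2-dimethyl-5-prenylchroman-6-yl]propyl}-5-(prenyloxy)phenyl carbonate | CCOC(=O)Oc1cc(OCC=C(C)C)ccc1C(O)CCc1cc(OCOC)c2OC(C)(C)CCc2c1CC=C(C)C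
F9 | step 10 | 3-(prenyloxy)phenyl acetate | CC(=O)Oc1cccc(OCC=C(C)C)c1
F10 | step 10 | 3-hydroxy-4-(2-methylbut-3-en-2-yl)phenyl acetate | C=CC(C)(C)c1ccc(OC(C)=O)cc1O
F11 | step 10 | 3-(methoxymethoxy)-4-(2-methylbut-3-en-2-yl)phenyl acetate | C=CC(C)(C)c1ccc(OC(C)=O)cc1OCOC
F12 | step 10 | 3-(methoxymethoxy)-4-(2-methylbut-3-en-2-yl)phenol | C=CC(C)(C)c1ccc(O)cc1OCOC
F13 | step 10 | rac-7-(methoxymethoxy)-6-(2-methylbut-3-en-2-yl)-2-phenyl-4-{2-[8-(methoxymethoxy)-2,2-dimethyl-5-prenylchroman-6-yl]ethyl}-4H-1,3,2-benzodioxaborinine | C=CC(C)(C)c1cc2C(CCc3cc(OCOC)c4OC(C)(C)CCc4c3CC=C(C)C)OB(c3ccccc3)Oc2cc1OCOC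
F14 | step 10 | 5-(methoxymethoxy)-2-{3-[8-(methoxymethoxy)-2,2-dimethyl-5-prenylchroman-6-yl]propyl}-4-(2-methylbut-3-en-2-yl)phenol | C=CC(C)(C)c1cc(CCCc2cc(OCOC)c3OC(C)(C)CCc3c2CC=C(C)C)c(O)cc1OCOC
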